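## Plan

- Locants are those of the target throughout. Ring A = C1–C5 and C10 (tiglate on C3, methyls on C4 and C5). Ring B = C5–C6–C7–C8–C9–C10 (isopropenyl C11–C13 on C7, ketone C8, senecioate on C9). β is the face of the C5 methyl. "Hydrindane core" means ring A cis-fused to the cyclopentane C5–C6–C8–C9–C10.
- Retrosynthesis: in ring B the ketone C8 sits between C7, which carries an allyl-cation-stabilising isopropenyl group, and C9, which carries an acyloxy group. This array is the product of a 1,2-shift, so the C6–C7 bond is cut and C6 is rebonded to C8. The precursor is a spiro vinyl epoxide (C8–O–C7) on the hydrindane core.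
- Further cuts: the C9 ester and the epoxide (directed epoxidation of a dienol), C8=C7 (Wittig), C9–O (Rubottom), the C9 methylene (diazomethane), C5–C6 and C8–C10 (dichloroketene [2+2] across C5=C10), the C3 ester and the C4 methyl (cuprate).
- Forward order: ring A first, then a cyclobutanone, then the cyclopentanone of the hydrindane core, and ring B only in the last step by one-carbon ring enlargement.
- Stereochemistry: C3 from the starting enone; C4 by anti cuprate addition; C5 and C10 by the suprafacial [2+2] anti to the C4 methyl; C9 by convex-face enol ether oxidation; the epoxide by hydroxyl-directed delivery; C7 by the course of the 1,2-shift.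

Key step: step 16

Assumption: enone 1 is treated as a purchasable chiral building block (otherwise three steps from 1,4-dioxaspiro[4.5]dec-6-en-8-one by asymmetric transfer hydrogenation, silylation and ketal hydrolysis); Me2CuLi, MeZnCl and CH2N2 are used as freshly prepared stock solutions.

## Route

Step 1
Reactants: 1 (R)-4-((tert-butyldimethylsilyl)oxy)cyclohex-2-en-1-one
Product: 2 (R)-4-((tert-butyldimethylsilyl)oxy)-2-iodocyclohex-2-en-1-one
Conditions: I2, pyridine, CH2Cl2, rt
Reagents that add atoms: iodine, II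
Why: α-Iodination of a cyclic enone by the iodine–pyridine addition–iodination–elimination sequence is general and should leave the silyloxy stereocentre untouched.

Step 2
Reactants: 2 (R)-4-((tert-butyldimethylsilyl)oxy)-2-iodocyclohex-2-en-1-one
Product: 3 (R)-4-((tert-butyldimethylsilyl)oxy)-2-methylcyclohex-2-en-1-one
Conditions: MeZnCl, Pd(PPh3)4 (cat.), THF, rt
Reagents that add atoms: methylzinc chloride, C[Zn]Cl
Why: Negishi cross-coupling of α-iodoenones with alkylzinc halides under zerovalent palladium catalysis is well established and should replace iodine by the future C5 methyl.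

Step 3
Reactants: 3 (R)-4-((tert-butyldimethylsilyl)oxy)-2-methylcyclohex-2-en-1-one
Product: 5 (3R,4R)-4-((tert-butyldimethylsilyl)oxy)-2,3-dimethylcyclohex-1-en-1-yl trifluoromethanesulfonate, via lithium enolate 4 (not isolated)
Conditions: Me2CuLi, Et2O, −78 to −20 °C; then PhNTf2, THF, −78 °C to rt
Reagents that add atoms: lithium dimethylcuprate, [Li+].C[Cu-]C; N-phenylbis(trifluoromethanesulfonimide), O=S(=O)(N(c1ccccc1)S(=O)(=O)C(F)(F)F)C(F)(F)F
Why: Conjugate addition of the Gilman cuprate should occur anti to the neighbouring silyloxy group (this sets C4 trans to the C3 oxygen), and O-triflation of the regio-defined enolate 4 fixes the double bond between C5 and C10.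

Step 4
Reactants: 5 (3R,4R)-4-((tert-butyldimethylsilyl)oxy)-2,3-dimethylcyclohex-1-en-1-yl trifluoromethanesulfonate
Product: 6 tert-butyl(((1R,2R)-2,3-dimethylcyclohex-3-en-1-yl)oxy)dimethylsilane
Conditions: Pd(OAc)2 (cat.), PPh3, Et3N, HCO2H, DMF, 60 °C
Reagents that add atoms: none
Why: Palladium-catalysed formate reduction of an enol triflate (hydride transfer to the alkenylpalladium with loss of CO2) should give the trisubstituted C5=C10 alkene without double-bond migration.

Step 5
Reactants: 6 tert-butyl(((1R,2R)-2,3-dimethylcyclohex-3-en-1-yl)oxy)dimethylsilane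
Product: 7 (1R,2R,3R,6S)-3-((tert-butyldimethylsilyl)oxy)-8,8-dichloro-1,2-dimethylbicyclo[4.2.0]octan-7-one
Conditions: Cl3CCOCl, activated Zn dust, POCl3, Et2O, rt (sonication)
Reagents that add atoms: trichloroacetyl chloride, O=C(Cl)C(Cl)(Cl)Cl
Why: The ketene–alkene [2+2] cycloaddition of dichloroketene is suprafacial on the alkene (C5 methyl and C10 hydrogen cis), bonds the carbonyl carbon (future C8) to the less substituted C10 and the CCl2 carbon (C6) to C5, and should take place anti to the pseudoaxial C4 methyl so that the two methyl groups end up cis.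

Step 6
Reactants: 7 (1R,2R,3R,6S)-3-((tert-butyldimethylsilyl)oxy)-8,8-dichloro-1,2-dimethylbicyclo[4.2.0]octan-7-one
Product: 8 3α-(tert-butyldimethylsilyloxy)-6,6-dichloro-4β,5β-dimethyl-10βH-hydrindane-core 8-ketone
Conditions: CH2N2, Et2O–MeOH, 0 °C
Reagents that add atoms: diazomethane, C=[N+]=[N-]
Why: Diazomethane ring expansion of an α,α-dichlorocyclobutanone (Tiffeneau–Demjanov-type 1,2-shift) is fast and regioselective because only the non-chlorinated α-carbon C10 migrates, which places the new methylene C9 between C8 and C10.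

Step 7
Reactants: 8 3α-(tert-butyldimethylsilyloxy)-6,6-dichloro-4β,5β-dimethyl-10βH-hydrindane-core 8-ketone
Product: 9 6,6-dichloro-3α-hydroxy-4β,5β-dimethyl-10βH-hydrindane-core 8-ketone
Conditions: HF (48% aq), MeCN, 0 °C to rt
Reagents that add atoms: none
Why: Acidic fluoride should cleave the secondary silyl ether while the base-sensitive α,α-dichloroketone, which a basic fluoride source would endanger, survives.

Step 8
Reactants: 9 6,6-dichloro-3α-hydroxy-4β,5β-dimethyl-10βH-hydrindane-core 8-ketone
Product: 10 6,6-dichloro-4β,5β-dimethyl-10βH-hydrindane-core 8-ketone 3α-tiglate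
Conditions: (E)-2-methylbut-2-enoyl chloride, pyridine, DMAP (cat.), CH2Cl2, 0 °C to rt
Reagents that add atoms: (E)-2-methylbut-2-enoyl chloride, O=C(Cl)/C(C)=C/C
Why: DMAP-catalysed acylation of the equatorial C3 alcohol installs the tiglate with retention at C3 and of the E geometry, so that no protecting-group change is needed after ring B exists.

Step 9
Reactants: 10 6,6-dichloro-4β,5β-dimethyl-10βH-hydrindane-core 8-ketone 3α-tiglate
Product: 11 8-(tert-butyldimethylsilyloxy)-6,6-dichloro-hydrindane-core 8(9)-ene 3α-tiglate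
Conditions: TBSOTf, Et3N, CH2Cl2, 0 °C
Reagents that add atoms: tert-butyldimethylsilyl trifluoromethanesulfonate, CC(C)(C)[Si](C)(C)OS(=O)(=O)C(F)(F)F
Why: Soft enolisation with a silyl triflate and an amine can only go toward C9 because C6 carries no hydrogen, so a single silyl enol ether should form while the less acidic ester stays untouched.

Step 10
Reactants: 11 8-(tert-butyldimethylsilyloxy)-6,6-dichloro-hydrindane-core 8(9)-ene 3α-tiglate
Product: 13 9β-(tert-butyldimethylsilyloxy)-6,6-dichloro-hydrindane-core 8-ketone 3α-tiglate, via silyloxy epoxide 12 (not isolated)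
Conditions: mCPBA, NaHCO3, CH2Cl2, −20 °C to rt
Reagents that add atoms: 3-chloroperoxybenzoic acid, O=C(OO)c1cccc(Cl)c1
Why: In this Rubottom oxidation the electron-rich enol ether (not the electron-poor tiglate alkene) should be epoxidised on the convex β face, anti to the adjacent C10–C1 bond, and 1,4-silyl shift in silyloxy epoxide 12 then gives the 9β-silyloxy ketone.

Step 11
Reactants: 13 9β-(tert-butyldimethylsilyloxy)-6,6-dichloro-hydrindane-core 8-ketone 3α-tiglate
Product: 14 9β-(tert-butyldimethylsilyloxy)-4β,5β-dimethyl-10βH-hydrindane-core 8-ketone 3α-tiglate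
Conditions: activated Zn dust, NH4Cl, MeOH, rt
Reagents that add atoms: none
Why: Reductive dechlorination of α,α-dichloroketones by zinc and a mild proton source is the standard sequel to the ketene/diazomethane sequence and should be much faster than cleavage of the α'-silyloxy group.

Step 12
Reactants: 14 9β-(tert-butyldimethylsilyloxy)-4β,5β-dimethyl-10βH-hydrindane-core 8-ketone 3α-tiglate
Product: 15 (E)-8-(2-methylallylidene)-9β-(tert-butyldimethylsilyloxy)-hydrindane-core 3α-tiglate
Conditions: (2-methylallyl)triphenylphosphonium chloride, KN(SiMe3)2, THF, −78 °C to rt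
Reagents that add atoms: (2-methylallyl)triphenylphosphonium chloride, [Cl-].C=C(C)C[P+](c1ccccc1)(c1ccccc1)c1ccccc1
Why: Wittig olefination with the semi-stabilised allylic ylide should give the exocyclic diene C8=C7–C11=C12, the E isomer (isopropenyl cis to C6) being favoured because the Z isomer suffers allylic 1,3-strain with the C9 silyloxy group.

Step 13
Reactants: 15 (E)-8-(2-methylallylidene)-9β-(tert-butyldimethylsilyloxy)-hydrindane-core 3α-tiglate
Product: 16 (E)-8-(2-methylallylidene)-9β-hydroxy-hydrindane-core 3α-tiglate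
Conditions: Bu4NF, AcOH, THF, 0 °C
Reagents that add atoms: none
Why: Buffered fluoride should remove the allylic silyl ether without touching the ester or the diene.

Step 14
Reactants: 16 (E)-8-(2-methylallylidene)-9β-hydroxy-hydrindane-core 3α-tiglate
Product: 17 7,8-epoxide (oxygen β on C8; isopropenyl on C7 cis to C6) of the 9β-hydroxy-hydrindane-core 3α-tiglate
Conditions: VO(acac)2 (cat.), t-BuOOH, CH2Cl2, 0 °C
Reagents that add atoms: tert-butyl hydroperoxide, CC(C)(C)OO
Why: Vanadium-catalysed epoxidation is directed by the allylic hydroxyl, so only the C8=C7 bond should react (not the isopropenyl or the enoate) and oxygen is delivered syn to the 9β-OH, which sets C8 and, through the E geometry, C7.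

Step 15
Reactants: 17 7,8-epoxide (oxygen β on C8; isopropenyl on C7 cis to C6) of the 9β-hydroxy-hydrindane-core 3α-tiglate
Product: 18 7,8-epoxy-hydrindane-core 9β-senecioate 3α-tiglate
Conditions: 3-methylbut-2-enoyl chloride, pyridine, DMAP (cat.), CH2Cl2, 0 °C
Reagents that add atoms: 3-methylbut-2-enoyl chloride, CC(C)=CC(Cl)=O
Why: Acylation of the secondary epoxy alcohol under basic conditions leaves the acid-sensitive vinyl epoxide intact, and pyridine in place of a trialkylamine limits deconjugation of the senecioyl group through a vinylketene.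

Step 16
Reactants: 18 7,8-epoxy-hydrindane-core 9β-senecioate 3α-tiglate
Product: 19 (1R,3R,4aR,5R,6R,8aS)-4a,5-dimethyl-1-((3-methylbut-2-enoyl)oxy)-2-oxo-3-(prop-1-en-2-yl)decahydronaphthalen-6-yl (E)-2-methylbut-2-enoate (target)
Conditions: BF3·OEt2 (0.3 equiv), CH2Cl2, −78 °C; cold NaHCO3 quench
Reagents that add atoms: none
Why: Coordination of BF3 to the epoxide oxygen should ionise the C7–O bond (allyl cation over C7–C11–C12; the C8–O bond is kept because a C8 cation would sit next to the electron-poor acyloxy carbon C9), and the C8–C6 bond then shifts to C7 while C8–O becomes the ketone, a semipinacol (Meinwald-type) rearrangement. The closest known reaction types are the Lewis-acid rearrangement of 2,3-epoxy alcohol esters and the ring-enlarging rearrangement of alkylidenecycloalkane oxides to 2-substituted cycloalkanones. Ring B (C5–C6–C7–C8–C9–C10) is closed not by a cyclisation but by a suprafacial 1,2-alkyl shift that enlarges the cyclopentane C5–C6–C8–C9–C10 by one carbon. The new stereocentre C7 is controlled by the epoxide: with the oxygen β on C8 and the isopropenyl group cis to C6, the least-motion rotation that aligns the C8–C6 bond with the emptying C7 orbital delivers C6 to the face that leaves the isopropenyl group β and equatorial, cis to the C9 oxygen, which is also the more stable epimer. The step needs C6 and not C9 to migrate, which the acyloxy group secures by lowering the migratory aptitude of C9, while its trans relation to C7 disfavours acyloxonium participation. Low temperature, a substoichiometric amount of acid and a bicarbonate quench should keep the isopropenyl double bond out of conjugation with the new ketone.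

## Compound list

1 | (R)-4-((tert-butyldimethylsilyl)oxy)cyclohex-2-en-1-one | O=C1CC[C@@H](O[Si](C)(C)C(C)(C)C)C=C1 | starting material
2 | (R)-4-((tert-butyldimethylsilyl)oxy)-2-iodocyclohex-2-en-1-one | O=C1CC[C@@H](O[Si](C)(C)C(C)(C)C)C=C1I | intermediate
3 | (R)-4-((tert-butyldimethylsilyl)oxy)-2-methylcyclohex-2-en-1-one | O=C1CC[C@@H](O[Si](C)(C)C(C)(C)C)C=C1C | intermediate
4 | lithium (3R,4R)-4-((tert-butyldimethylsilyl)oxy)-2,3-dimethylcyclohex-1-en-1-olate | CC1=C(O[Li])CC[C@@H](O[Si](C)(C)C(C)(C)C)[C@@H]1C | intermediate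
5 | (3R,4R)-4-((tert-butyldimethylsilyl)oxy)-2,3-dimethylcyclohex-1-en-1-yl trifluoromethanesulfonate | CC1=C(OS(=O)(=O)C(F)(F)F)CC[C@@H](O[Si](C)(C)C(C)(C)C)[C@@H]1C | intermediate
6 | tert-butyl(((1R,2R)-2,3-dimethylcyclohex-3-en-1-yl)oxy)dimethylsilane | CC1=CCC[C@@H](O[Si](C)(C)C(C)(C)C)[C@@H]1C | intermediate
7 | (1R,2R,3R,6S)-3-((tert-butyldimethylsilyl)oxy)-8,8-dichloro-1,2-dimethylbicyclo[4.2.0]octan-7-one (cyclobutanone C5–C6Cl2–C8(=O)–C10) | O=C1[C@H]2CC[C@@H](O[Si](C)(C)C(C)(C)C)[C@H](C)[C@@]2(C)C1(Cl)Cl | intermediate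
8 | hydrindane-core 8-ketone: 6,6-dichloro; 3α-OTBS; 4β,5β-dimethyl; 10β-H | O=C1C[C@H]2CC[C@@H](O[Si](C)(C)C(C)(C)C)[C@H](C)[C@@]2(C)C1(Cl)Cl | intermediate
9 | hydrindane-core 8-ketone: 6,6-dichloro; 3α-OH; 4β,5β-dimethyl; 10β-H | O=C1C[C@H]2CC[C@@H](O)[C@H](C)[C@@]2(C)C1(Cl)Cl | intermediate
10 | hydrindane-core 8-ketone: 6,6-dichloro; 3α-tiglate; 4β,5β-dimethyl; 10β-H | O=C1C[C@H]2CC[C@@H](OC(=O)/C(C)=C/C)[C@H](C)[C@@]2(C)C1(Cl)Cl | intermediate
11 | silyl enol ether C8(OTBS)=C9 of 10 | CC(C)(C)[Si](C)(C)OC1=C[C@H]2CC[C@@H](OC(=O)/C(C)=C/C)[C@H](C)[C@@]2(C)C1(Cl)Cl | intermediate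
12 | 8β,9β-epoxide of 11 (8α-OTBS) | CC(C)(C)[Si](C)(C)O[C@@]12O[C@@H]1[C@H]3CC[C@@H](OC(=O)/C(C)=C/C)[C@H](C)[C@@]3(C)C2(Cl)Cl | intermediate
13 | hydrindane-core 8-ketone: 6,6-dichloro; 9β-OTBS; 3α-tiglate | O=C1[C@H](O[Si](C)(C)C(C)(C)C)[C@H]2CC[C@@H](OC(=O)/C(C)=C/C)[C@H](C)[C@@]2(C)C1(Cl)Cl | intermediate
14 | hydrindane-core 8-ketone: 9β-OTBS; 3α-tiglate; 4β,5β-dimethyl; 10β-H | O=C1[C@H](O[Si](C)(C)C(C)(C)C)[C@H]2CC[C@@H](OC(=O)/C(C)=C/C)[C@H](C)[C@@]2(C)C1 | intermediate
15 | (E)-diene C8=C7H–C11(CH3)=C12H2 on the hydrindane core: 9β-OTBS; 3α-tiglate | C=C(C)/C=C1/[C@H](O[Si](C)(C)C(C)(C)C)[C@H]2CC[C@@H](OC(=O)/C(C)=C/C)[C@H](C)[C@@]2(C)C1 | intermediate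
16 | (E)-dienol: as 15 with 9β-OH | C=C(C)/C=C1/[C@H](O)[C@H]2CC[C@@H](OC(=O)/C(C)=C/C)[C@H](C)[C@@]2(C)C1 | intermediate
17 | spiro 7,8-epoxide (O β on C8; isopropenyl on C7 cis to C6): 9β-OH; 3α-tiglate | C=C(C)[C@@H]1O[C@@]12[C@H](O)[C@H]3CC[C@@H](OC(=O)/C(C)=C/C)[C@H](C)[C@@]3(C)C2 | intermediate
18 | spiro 7,8-epoxide: 9β-senecioate; 3α-tiglate | C=C(C)[C@@H]1O[C@@]12[C@H](OC(=O)C=C(C)C)[C@H]3CC[C@@H](OC(=O)/C(C)=C/C)[C@H](C)[C@@]3(C)C2 | intermediate
19 | (1R,3R,4aR,5R,6R,8aS)-4a,5-dimethyl-1-((3-methylbut-2-enoyl)oxy)-2-oxo-3-(prop-1-en-2-yl)decahydronaphthalen-6-yl (E)-2-methylbut-2-enoate | C=C(C)[C@H]1C[C@@]2(C)[C@H](CC[C@@H](OC(=O)/C(C)=C/C)[C@@H]2C)[C@@H](OC(=O)C=C(C)C)C1=O | target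

## Step count and risks

Total step count: 16. Longest linear sequence: 16 steps (1 to 19).

Steps most likely to fail, riskiest first:

Step 16. After ionisation of the epoxide the acyloxy-bearing C9 may migrate in place of C6, the senecioate carbonyl may trap the allyl cation, or the isopropenyl double bond may drift into conjugation under the Lewis acid. The fallback sets out from 14 and comes back at 19. It enlarges ring B one stage earlier by a diazoalkane homologation in which the silyloxy-bearing C9 is the non-migrating carbon, and adds the isopropenyl group afterwards. Ketone 14 with Me3SiCHN2 and catalytic Sc(OTf)3 should give, after 1,3-silyl shift, the ring-enlarged trimethylsilyl enol ether F7. Mukaiyama aldol addition to acetone (TiCl4, CH2Cl2, −78 °C) should then give the 7-(2-hydroxypropan-2-yl) ketone F8. Dehydration with SOCl2 and pyridine should give the 7-isopropenyl ketone F9, and HF·pyridine the 9β-hydroxy ketone F10. Acylation with 3-methylbut-2-enoyl chloride and pyridine then gives 19.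

Step 5. Facial selectivity may be poor, because in the half-chair with the C4 methyl pseudoaxial the trans C3 silyloxy group is axial on the very face the ketene has to reach. The fallback sets out from 6 and comes back at 10. It inverts C3 for the cycloaddition and restores it when the tiglate is put on. Bu4NF should give (1R,2R)-2,3-dimethylcyclohex-3-en-1-ol F1. A Mitsunobu reaction with formic acid (PPh3, DIAD) should give the cis formate F2, whose ester is equatorial when the C4 methyl is axial. Dichloroketene cycloaddition and diazomethane ring expansion as in steps 5 and 6 should give the 3β-formyloxy dichlorocyclobutanone F3 and the 3β-formyloxy dichlorocyclopentanone F4. HCl in methanol should give the 3β-alcohol F5. Mitsunobu esterification of F5 with (E)-2-methylbut-2-enoic acid then gives 10 with inversion at C3.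

Step 12. The basic ylide may deprotonate the hindered α-silyloxy ketone instead of adding to it, or the E/Z ratio may be unfavourable. The fallback sets out from 14 and comes back at 15. It adds the carbon chain with a weakly basic allyl metal and makes the double bond by dehydration. 2-Methylallylmagnesium chloride with CeCl3 (THF, −78 °C) should add anti to the silyloxy group to give the tertiary homoallylic alcohol F6. Syn-dehydration with methyl N-(triethylammoniumsulfonyl)carbamate (toluene, 50 °C) toward the allylic C7 hydrogens should then give diene 15.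

## Further compounds

F1 | step 5 | (1R,2R)-2,3-dimethylcyclohex-3-en-1-ol | CC1=CCC[C@@H](O)[C@@H]1C
F2 | step 5 | (1S,2R)-2,3-dimethylcyclohex-3-en-1-yl formate | CC1=CCC[C@H](OC=O)[C@@H]1C
F3 | step 5 | 3β-formyloxy analogue of cyclobutanone 7 | O=C1[C@H]2CC[C@H](OC=O)[C@H](C)[C@@]2(C)C1(Cl)Cl
F4 | step 5 | 3β-formyloxy-6,6-dichloro hydrindane-core 8-ketone | O=C1C[C@H]2CC[C@H](OC=O)[C@H](C)[C@@]2(C)C1(Cl)Cl
F5 | step 5 | 3β-hydroxy-6,6-dichloro hydrindane-core 8-ketone | O=C1C[C@H]2CC[C@H](O)[C@H](C)[C@@]2(C)C1(Cl)Cl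
F6 | step 12 | 8β-hydroxy-8α-(2-methylallyl)-9β-OTBS hydrindane-core 3α-tiglate | C=C(C)C[C@@]1(O)[C@H](O[Si](C)(C)C(C)(C)C)[C@H]2CC[C@@H](OC(=O)/C(C)=C/C)[C@H](C)[C@@]2(C)C1
F7 | step 16 | ring-enlarged trimethylsilyl enol ether C8(OTMS)=C7 (cis-decalin; 9β-OTBS; 3α-tiglate) | C[Si](C)(C)OC1=CC[C@@]2(C)[C@H](CC[C@@H](OC(=O)/C(C)=C/C)[C@@H]2C)[C@H]1O[Si](C)(C)C(C)(C)C
F8 | step 16 | 7β-(2-hydroxypropan-2-yl)-9β-OTBS decalin-8-one 3α-tiglate | CC(C)(O)[C@H]1C[C@@]2(C)[C@H](CC[C@@H](OC(=O)/C(C)=C/C)[C@@H]2C)[C@@H](O[Si](C)(C)C(C)(C)C)C1=O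
F9 | step 16 | 7β-isopropenyl-9β-OTBS decalin-8-one 3α-tiglate | C=C(C)[C@H]1C[C@@]2(C)[C@H](CC[C@@H](OC(=O)/C(C)=C/C)[C@@H]2C)[C@@H](O[Si](C)(C)C(C)(C)C)C1=O
F10 | step 16 | 7β-isopropenyl-9β-hydroxy decalin-8-one 3α-tiglate | C=C(C)[C@H]1C[C@@]2(C)[C@H](CC[C@@H](OC(=O)/C(C)=C/C)[C@@H]2C)[C@@H](O)C1=O
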